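Flask alder has converted 3.66 mM of starting material, by the mean of its readings from 4.00 h on, against 20.0 mM of partner charged. That leaves 16.3 mM unaccounted for. Call this T, the partner toll: partner charged minus starting material converted.

| flask | starting material | partner | remark | time |
|---|---|---|---|---|
| alder | 20 mM | 20 mM | the very flask that is asked about, followed so far |  |
| birch | 13 mM | 20 mM | run made earlier |  |
| flask | 20 mM | 20.0 mM |  | 20 h |

alder run (percent of the starting material charged)

| time / h | target / % | starting material / % |
|---|---|---|
| 1.50 | 2.9 | 97.7 |
| 4.00 | 17.7 | 82.7 |
| 8.00 | 17.3 | 80.9 |
| 12.0 | 17.0 | 81.5 |

birch run (percent of the starting material charged)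

| time / min | target / % | starting material / % |
|---|---|---|
| 15.0 | 0.3 | 100.3 |
| 30.0 | 0.3 | 99.6 |
| 50.0 | 0 | 99.5 |
| 60.0 | 0.5 | 98.4 |

(scatter of a reading: 0.5 percentage points)

- target that was removed still counts
- the numbers in the tables scatter with a standard deviation of 0.5 percentage points
- steps that have been proposed: target -> over-reaction product; partner -> decomposed reagent; starting material + partner + target -> 2 target; starting material + partner -> target
- additions bring no volume worth counting

- Wednesday's: at 20 h add starting material, 50.0% of the amount charged, then wait 10 h
- Sunday's: change nothing and wait 10 h more
- Thursday's: at 20 h take out 90% of the target then present, then wait 10 h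
- Friday's: at 20 h add partner, 100% of the amount charged, then wait 10 h

1. target, in percent of the starting material first charged, at 20 h
2. the remedy with the largest gain of target, or "none" below 2 percentage points (Wednesday's / Sunday's / Thursday's / Friday's / none)
3. target present, with what was taken out counted in, in percent of the starting material first charged, after Sunday's
4. target present, with what was taken out counted in, in percent of the starting material first charged, after Friday's

Target reads 0.5% in birch at 60.0 min and 2.9% in alder at 1.50 h, then jumps in alder to 17.7% at 4.00 h, so it behaves like a growth with a slow start. Starting material in alder then reads 82.7%, 80.9% and 81.5%, a plateau as far as a scatter of 0.5 percentage points lets one tell. My reckoning takes that race as settled: partner was draining to decomposed reagent while target grew, and T is what the drain collected.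

Now turn the question round. If T stayed at its alder value, which is an assumption and no bound, partner would have to pay T and also match the 20 mM of starting material for starting material to finish, 36.3 mM together. Flask alder holds 20.0 mM, which is less by 16.3 mM, so I take partner as the limiting reagent. Waiting, adding starting material or removing target brings no partner, so I expect target near its plateau. Friday's brings 20.0 mM. If it paid T in full, that dose would leave 18.3% of new target on top of the plateau, and that low estimate is my commitment.

The forecast gives 16.4% now, 15.7% after Sunday's and 89% after Friday's, and it picks Friday's: “Fresh partner, with 16% target already seeding, reacts far faster than it decays”. Its Friday figure stands above my estimate, which with the plateau readings added comes to 35.6% of target.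

The flask gives 17.0% at 20 h, 16.3% after Sunday's and 78.3% after Friday's. The best remedy is Friday's, with a gain of 61 points.

    target → over-reaction product (k = 7.27 × 10⁻⁵ min⁻¹)
    partner → decomposed reagent (k = 0.0101 min⁻¹)
    starting material + partner + target → 2 target (k = 227 M⁻² min⁻¹)
    starting material + partner → target (k = 6.71 × 10⁻⁴ M⁻¹ min⁻¹)

Flask alder has stopped converting but is not at rest. At 200 h starting material still stands at 81.6% and partner at 0%, yet target has fallen to 7.76% and over-reaction product has risen to 10.6%, on a half-life of 160 h, long against 20 h. Friday's is where the forecast parts from the flask, by 11 points. Its dose added 12.3 mM of target, so the second toll is 7.75 mM, smaller than T but well above nothing.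

The neighbour flask charged with 50 mM of partner stands above 36.3 mM, so T held at its alder value gives a finish there with 13.7 mM of partner to spare. That neighbour flask ends at 0.89% starting material and 91.2% target, but with partner at 0% and T at 30.2 mM, more than in alder.

All runs were generated by integration on assumed constants; the scatter is artificial.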